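## Retrosynthetic overview

1. Target ⇐ Wittig olefination, convex-face hydrogenation and acetal cleavage, from an enantiopure ring A ketone of the cyclohexane-fused [3]-ladderane and a C8 phosphonium salt carrying benzylidene-protected glycerol.
2. Ketone ⇐ trans-diol on ring A (cyclic sulfate, regioselective hydride opening, oxidation); the chiral pool fixes the absolute configuration.
3. Ladder ⇐ key step: thermal 6π then photochemical 4π electrocyclization of a ring-A-fused cycloocta-1,3,5-triene.
4. Triene ⇐ dipotassium cyclooctatetraenide plus the L-threitol-derived 1,4-ditosylate (double alkylation).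
5. Ring order: A (alkylation) → B (6π) → C and D together (4π).

Conventions: ring A = cyclohexane; rings B, C, D = cyclobutanes in ladder order, B fused to A. Locants follow tetracyclo[6.4.0.0(2,7).0(3,6)]dodecane: C1/C8 = A–B fusion, C2/C7 = B–C fusion, C3/C6 = C–D fusion, C4/C5 = ring D, C9–C12 = ring A, and C10 is the carbon that bears the chain in the target. "Convex face" of ring A = the face of H-1/H-8, away from ring B.

Assumption: hydride opens the cyclic sulfate at the carbon whose oxygen lies on the ring B side (C11); if the opposite regiochemistry were found, the D-threitol ditosylate would be used in the same route. The sulfur epimers of the cyclic sulfite and the E/Z isomers of the Wittig alkene are carried as mixtures, since both elements vanish in the next operation.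

## Route

Step 1
Reactants: 1 cyclooctatetraene; 2 (4S,5S)-4,5-bis(tosyloxymethyl)-2,2-dimethyl-1,3-dioxolane
Product: 4 (10S,11S)-10,11-isopropylidenedioxy-cis-bicyclo[6.4.0]dodeca-2,4,6-triene, via dipotassium cyclooctatetraenide 3 (not isolated)
Conditions: K (2.2 equiv), THF, rt; then 2 (0.9 equiv) in THF, slow addition, −40 °C → rt
Reagents that add atoms: none
Why: Two-electron reduction gives the aromatic dianion, which undergoes double SN2 alkylation by the primary tosylates, the intramolecular second alkylation at the adjacent carbon closing ring A cis-fused; because the trans-acetonide tether is C2-symmetric, the two possible cis fusions are the same compound, so one enantiopure stereoisomer forms with C10/C11 taken unchanged from L-tartaric acid.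

Step 2
Reactants: 4 (10S,11S)-10,11-isopropylidenedioxy-cis-bicyclo[6.4.0]dodeca-2,4,6-triene
Product: 6 cis-anti-cis-anti-cis-tetracyclo[6.4.0.0(2,7).0(3,6)]dodec-4-ene-10,11-diol acetonide (10S,11S), via tricyclic cyclohexadiene 5 (not isolated)
Conditions: degassed heptane (0.01 M), 70 °C, 1 h (dark); then hν (254 nm, quartz), 40 °C
Reagents that add atoms: none
Why: Proposed new method: the fused cyclooctatriene closes thermally by a reversible disrotatory 6π electrocyclization (cyclooctatriene/bicyclo[4.2.0]octadiene valence tautomerism), giving ring B cis-fused with the diene ring on the less hindered face anti to ring A; the s-cis cyclohexadiene then closes photochemically by a disrotatory 4π electrocyclization away from ring B (closest known type: photoclosure of cis-1,2-dihydrophthalic anhydride to a bicyclo[2.2.0]hexene), and the product is transparent at 254 nm and accumulates, which sets all six ladder stereocentres.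

Step 3
Reactants: 6 cis-anti-cis-anti-cis-tetracyclo[6.4.0.0(2,7).0(3,6)]dodec-4-ene-10,11-diol acetonide
Product: 8 (10S,11S)-cis-anti-cis-anti-cis-tetracyclo[6.4.0.0(2,7).0(3,6)]dodecane-10,11-diol, via saturated acetonide 7 (not isolated)
Conditions: KO2CN=NCO2K, AcOH, MeOH, 0 °C → rt; then 1 M HCl, rt
Reagents that add atoms: none
Why: Diimide reduction transfers H2 concertedly and selectively to the strained cis-cyclobutene without touching the ladder σ-bonds (no new stereocentre), and aqueous acid then hydrolyses the strained trans-fused acetonide.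

Step 4
Reactants: 8 (10S,11S)-ladderane-10,11-diol
Product: 10 (10S,11S)-ladderane-10,11-diyl cyclic sulfate, via cyclic sulfite 9 (not isolated)
Conditions: SOCl2, Et3N, CH2Cl2, 0 °C; then RuCl3 (cat.), NaIO4, MeCN/H2O, 0 °C
Reagents that add atoms: thionyl chloride O=S(Cl)Cl; sodium periodate [Na+].[O-]I(=O)(=O)=O
Why: Sharpless cyclic sulfate synthesis, in which the diol forms the cyclic sulfite and RuO4 generated in situ oxidizes it at sulfur, leaving both carbinol centres untouched.

Step 5
Reactants: 10 (10S,11S)-ladderane-10,11-diyl cyclic sulfate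
Product: 12 (10R)-ladderan-10-ol (OH on the convex face; trans to ring B), via lithium alkyl sulfate 11 (not isolated)
Conditions: LiEt3BH, THF, 0 °C → rt; then H2SO4 (cat.), H2O, THF, rt
Reagents that add atoms: none
Why: SN2 hydride opening of a cyclic sulfate, regiocontrolled by the ring system: backside attack at C11 comes from the open convex face, whereas attack at C10 would have to pass under ring A next to ring B, so C11 becomes CH2 and the C10 oxygen survives; the minor regioisomer is a diastereomer and is removed by chromatography, so enantiopurity is not at stake.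

Step 6
Reactants: 12 (10R)-ladderan-10-ol
Product: 13 cis-anti-cis-anti-cis-tetracyclo[6.4.0.0(2,7).0(3,6)]dodecan-10-one
Conditions: Dess–Martin periodinane, CH2Cl2, rt
Reagents that add atoms: none
Why: Dess–Martin oxidation; the ketone has no stereocentre alpha to it, and its position at C10 rather than C11 now carries the absolute stereochemical information.

Step 7
Reactants: 14 cis-2-phenyl-1,3-dioxan-5-ol (cis-1,3-O-benzylideneglycerol); 15 1,8-dibromooctane
Product: 17 cis-5-(8-bromooctyloxy)-2-phenyl-1,3-dioxane, via sodium alkoxide 16 (not isolated)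
Conditions: NaH, DMF, 0 °C; then 15 (3 equiv), n-Bu4NI (cat.), rt
Reagents that add atoms: none
Why: Williamson ether synthesis of the secondary alkoxide on a primary bromide, with excess dibromide suppressing double alkylation.

Step 8
Reactants: 17 cis-5-(8-bromooctyloxy)-2-phenyl-1,3-dioxane; 18 triphenylphosphine
Product: 19 [8-(cis-2-phenyl-1,3-dioxan-5-yloxy)octyl]triphenylphosphonium bromide
Conditions: MeCN, 80 °C
Reagents that add atoms: none
Why: SN2 quaternization of triphenylphosphine by the primary bromide.

Step 9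
Reactants: 19 [8-(cis-2-phenyl-1,3-dioxan-5-yloxy)octyl]triphenylphosphonium bromide; 13 ladderan-10-one
Product: 21 10-[8-(cis-2-phenyl-1,3-dioxan-5-yloxy)octylidene]ladderane (E/Z mixture), via phosphorus ylide 20 (not isolated)
Conditions: NaN(SiMe3)2, THF, 0 °C; then 13, 0 °C → rt
Reagents that add atoms: none
Why: Wittig olefination of the unhindered cyclohexanone by a non-stabilized ylide; alkene geometry is irrelevant because the alkene is hydrogenated next.

Step 10
Reactants: 21 10-[8-(cis-2-phenyl-1,3-dioxan-5-yloxy)octylidene]ladderane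
Product: 23 target 2-O-[8-(ladderan-10-yl)octyl]glycerol (CNP0193334.1), via saturated benzylidene acetal 22 (not isolated)
Conditions: H2 (1 atm), [Ir(cod)(PCy3)(py)]PF6 (cat.), CH2Cl2, rt; then 1 M HCl, THF, rt
Reagents that add atoms: none
Why: Crabtree hydrogenation delivers H2 to the trisubstituted alkene from the convex face of ring A, which places H-10 cis to H-1/H-8 and the chain cis to ring B as in the target; acid hydrolysis then removes the benzylidene acetal.

## Compound list

1 | cyclooctatetraene | C1=CC=CC=CC=C1 | starting material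
2 | (4S,5S)-4,5-bis(tosyloxymethyl)-2,2-dimethyl-1,3-dioxolane (1,4-di-O-tosyl-2,3-O-isopropylidene-L-threitol) | CC1(C)O[C@@H](COS(=O)(=O)c2ccc(C)cc2)[C@H](COS(=O)(=O)c2ccc(C)cc2)O1 | starting material
3 | dipotassium cyclooctatetraenide | [K+].[K+].[CH-]1C=CC=CC=C[CH-]1 | intermediate
4 | (10S,11S)-10,11-isopropylidenedioxy-cis-bicyclo[6.4.0]dodeca-2,4,6-triene (ring-enforced all-Z triene) | CC1(C)O[C@@H]2[C@@H](O1)C[C@@H]3[C@H](C2)C=CC=CC=C3 | intermediate
5 | (10S,11S)-10,11-isopropylidenedioxy-cis-anti-cis-tricyclo[6.4.0.0(2,7)]dodeca-3,5-diene (ring A anti to the cyclohexadiene across ring B) | CC1(C)O[C@@H]2[C@@H](O1)C[C@@H]3[C@H](C2)[C@H]4C=CC=C[C@@H]34 | intermediate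
6 | (10S,11S)-cis-anti-cis-anti-cis-tetracyclo[6.4.0.0(2,7).0(3,6)]dodec-4-ene-10,11-diol acetonide | CC1(C)O[C@@H]2[C@@H](O1)C[C@@H]3[C@H](C2)[C@H]4[C@@H]5C=C[C@@H]5[C@@H]34 | intermediate
7 | (10S,11S)-cis-anti-cis-anti-cis-tetracyclo[6.4.0.0(2,7).0(3,6)]dodecane-10,11-diol acetonide | CC1(C)O[C@@H]2[C@@H](O1)C[C@@H]3[C@H](C2)[C@H]4[C@@H]5CC[C@@H]5[C@@H]34 | intermediate
8 | (10S,11S)-cis-anti-cis-anti-cis-tetracyclo[6.4.0.0(2,7).0(3,6)]dodecane-10,11-diol (10-OH trans to ring B, 11-OH cis to ring B) | O[C@@H]1[C@@H](O)C[C@@H]2[C@H](C1)[C@H]1[C@@H]3CC[C@@H]3[C@@H]21 | intermediate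
9 | cyclic sulfite of diol 8 (sulfur epimers) | O=S1O[C@@H]2[C@@H](O1)C[C@@H]3[C@H](C2)[C@H]4[C@@H]5CC[C@@H]5[C@@H]34 | intermediate
10 | cyclic sulfate of diol 8 | O=S1(=O)O[C@@H]2[C@@H](O1)C[C@@H]3[C@H](C2)[C@H]4[C@@H]5CC[C@@H]5[C@@H]34 | intermediate
11 | lithium (10R)-ladderan-10-yl sulfate | [Li+].[O-]S(=O)(=O)O[C@@H]1CC[C@@H]2[C@H](C1)[C@H]1[C@@H]3CC[C@@H]3[C@@H]21 | intermediate
12 | (10R)-cis-anti-cis-anti-cis-tetracyclo[6.4.0.0(2,7).0(3,6)]dodecan-10-ol (OH trans to ring B) | O[C@@H]1CC[C@@H]2[C@H](C1)[C@H]1[C@@H]3CC[C@@H]3[C@@H]21 | intermediate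
13 | cis-anti-cis-anti-cis-tetracyclo[6.4.0.0(2,7).0(3,6)]dodecan-10-one | O=C1CC[C@@H]2[C@H](C1)[C@H]1[C@@H]3CC[C@@H]3[C@@H]21 | intermediate
14 | cis-2-phenyl-1,3-dioxan-5-ol | O[C@H]1CO[C@@H](c2ccccc2)OC1 | starting material
15 | 1,8-dibromooctane | BrCCCCCCCCBr | starting material
16 | sodium cis-2-phenyl-1,3-dioxan-5-olate | [Na+].[O-][C@H]1CO[C@@H](c2ccccc2)OC1 | intermediate
17 | cis-5-(8-bromooctyloxy)-2-phenyl-1,3-dioxane | O(CCCCCCCCBr)[C@H]1CO[C@@H](c2ccccc2)OC1 | intermediate
18 | triphenylphosphine | c1ccc(cc1)P(c1ccccc1)c1ccccc1 | starting material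
19 | [8-(cis-2-phenyl-1,3-dioxan-5-yloxy)octyl]triphenylphosphonium bromide | O(CCCCCCCC[P+](c1ccccc1)(c1ccccc1)c1ccccc1)[C@H]1CO[C@@H](c2ccccc2)OC1.[Br-] | intermediate
20 | [8-(cis-2-phenyl-1,3-dioxan-5-yloxy)octylidene]triphenylphosphorane | O(CCCCCCCC=P(c1ccccc1)(c1ccccc1)c1ccccc1)[C@H]1CO[C@@H](c2ccccc2)OC1 | intermediate
21 | 10-[8-(cis-2-phenyl-1,3-dioxan-5-yloxy)octylidene]-cis-anti-cis-anti-cis-tetracyclo[6.4.0.0(2,7).0(3,6)]dodecane (E/Z mixture) | O(CCCCCCCC=C1CC[C@@H]2[C@H](C1)[C@H]1[C@@H]3CC[C@@H]3[C@@H]21)[C@H]1CO[C@@H](c2ccccc2)OC1 | intermediate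
22 | cis-5-{8-[ladderan-10-yl]octyloxy}-2-phenyl-1,3-dioxane (chain at C10 cis to ring B) | O(CCCCCCCC[C@H]1CC[C@@H]2[C@H](C1)[C@H]1[C@@H]3CC[C@@H]3[C@@H]21)[C@H]1CO[C@@H](c2ccccc2)OC1 | intermediate
23 | 2-{8-[cis-anti-cis-anti-cis-tetracyclo[6.4.0.0(2,7).0(3,6)]dodecan-10-yl]octyloxy}propane-1,3-diol (H-10 cis to H-1/H-8) | OCC(CO)OCCCCCCCC[C@H]1CC[C@@H]2[C@H](C1)[C@H]1[C@@H]3CC[C@@H]3[C@@H]21 | target

## Step count and risks

Total: 10 steps. Longest linear sequence: 8 steps (steps 1–6, 9, 10); the side chain takes 2 steps (7, 8).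

Most likely to fail:

Step 2. The closed tautomer must dominate the thermal equilibrium, or the open triene will be photolysed along its own channels; the 4π closure may also give some syn ladder. Fallback: setting out from 4, heat with Fe2(CO)9 (benzene, 40 °C, then toluene, 100 °C), which traps the closed valence tautomer as the tricarbonyl(η4-diene)iron complex F1 (iron on the diene face anti to ring B) and can be purified. Decomplexation with CuCl2 in EtOH at 0 °C then frees the tricyclic diene cold, where it cannot reopen. The fallback comes back to the route at 5, which is irradiated at −20 °C (254 nm) to give 6.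

Step 5. Hydride may act as a base or attack sulfur, the SN2 at the trans-fused secondary carbon may be slow, and the regioselectivity may be modest. Fallback: setting out from 10, open the sulfate with sodium benzeneselenolate (PhSeSePh, NaBH4, EtOH/THF), a large, soft, non-basic nucleophile that enters at C11 from the convex face, to give the sodium selanyl alkyl sulfate F2. Acid hydrolysis gives the cis-hydroxy selenide F3, purified from its regioisomer. Radical cleavage of the C–Se bond (Bu3SnH, AIBN, PhMe, 80 °C) comes back to the route at 12.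

Step 10. The alkene is remote from the ring fusion, so the facial bias of the hydrogenation may be only moderate. Fallback: setting out from 12 (bypassing steps 6, 8 and 9), TsCl/pyridine gives the C10 tosylate F4. Bromide 17 with Mg in THF gives the Grignard reagent F5. A copper-catalysed sp3–sp3 coupling (CuI (cat.), TMEDA, LiOMe, THF, 0 °C) proceeds by SN2 with inversion, so the convex leaving group is replaced by the chain on the ring B face with no selectivity question. This comes back to the route at 22, which the acid treatment of step 10 converts to 23.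

## Further compounds

F1 | step 2 | tricarbonyl(η4-diene)iron complex of tricyclic diene 5 | CC1(C)O[C@@H]2[C@@H](O1)C[C@@H]3[C@H](C2)[C@H]4C=CC=C[C@@H]34.[Fe].[C-]#[O+].[C-]#[O+].[C-]#[O+]
F2 | step 5 | sodium (10S,11R)-11-(phenylselanyl)ladderan-10-yl sulfate (O and Se cis, both on the convex face) | [Na+].[O-]S(=O)(=O)O[C@@H]1[C@H]([Se]c2ccccc2)C[C@@H]2[C@H](C1)[C@H]1[C@@H]3CC[C@@H]3[C@@H]21
F3 | step 5 | cis-11-(phenylselanyl)ladderan-10-ol (OH and SePh on the convex face) | O[C@@H]1[C@H]([Se]c2ccccc2)C[C@@H]2[C@H](C1)[C@H]1[C@@H]3CC[C@@H]3[C@@H]21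
F4 | step 10 | (10R)-ladderan-10-yl 4-methylbenzenesulfonate (OTs trans to ring B) | Cc1ccc(cc1)S(=O)(=O)O[C@@H]1CC[C@@H]2[C@H](C1)[C@H]1[C@@H]3CC[C@@H]3[C@@H]21
F5 | step 10 | [8-(cis-2-phenyl-1,3-dioxan-5-yloxy)octyl]magnesium bromide | Br[Mg]CCCCCCCCO[C@H]1CO[C@@H](c2ccccc2)OC1
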